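The stirred vessel takes in X at a steady rate under held G, with none of G in solution at the start.

| setting | alpha | beta | flask |
|---|---|---|---|
| X | 11 mM (fed, over 10 h) | 7.4 mM (fed, over 10 h) | 11 mM (fed, over 10 h) |
| G | 5.7 mM (held) | 5.7 mM (held) | 5.7 mM (held) |
| remark | the very flask that is asked about, followed so far | run made earlier |  |
| time |  |  | 4.0 d |

- alpha (time / h: D / %): 1.00: 0; 2.00: 0; 3.00: 1; 4.00: 3; 6.00: 3; 8.00: 7
- beta (time / h: D / %): 3.00: 0; 5.00: 4; 8.00: 7; 10.0: 12; 15.0: 23; 25.0: 31; 40.0: 33

(readings scatter by 1.5 percentage points)

- at the start none of G is in solution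
- percentages count the whole charge, also what has not yet gone in

- the moment within 4.0 d at which there is most D
- the amount of D, in percent of the X charged, at that time

Alpha, the flask asked about, and beta stand level at 8.00 h, with 7% and 7% of D, though alpha holds 1.49 times beta's charge. A percentage rate that ignores the charge points to a pseudo-first-order step, first order in X with dissolved G frozen at one level, so beta's later course can stand for alpha's. Beta gains from 7% to 23% by 15.0 h. With X counted as the whole charge, that gives 43.8 h for the X clock, the time in which X, its partner frozen, falls to 36.8% of itself. X is really below the whole charge, so this clock runs long.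

Two first-order steps in a row, X to D and D onward, with equal clocks top D out one clock after the feed's midpoint, which here makes 2.03 d, a late edge. They would top out at 36.8%, but beta reads 33% at 40.0 h, so this reckoning takes beta's reading as the height.

The forecast gives 2 d (1.2 d to 4 d) and 32% (25% to 39%), on the ground that “the percentage rate barely depends on the X level”.

The flask gives 32.1% at 1.55 d.

    X + D → E (k = 0.0110 M⁻¹ min⁻¹)
    Q + D → L (k = 0.220 M⁻¹ min⁻¹)
    G ⇌ Q, rate k3*(csat - [Q]) (kL = 0.00230 min⁻¹)
    2 Q → J (k = 0.270 M⁻¹ min⁻¹)
    X + Q → D (k = 0.200 M⁻¹ min⁻¹)

At 0.417 d, the end of the feed, the flask holds Q, the dissolved G, at 2.40 mM and X at 87.4%. At 1.55 d the flask holds Q at 2.46 mM and X at 38.4%, which makes a clock of 33.0 h, shorter than the 43.8 h read from beta. At 1.84 d the flask's D goes to L 15 times faster than to E, and at 4.00 d L holds 72.5% against 10.0% for E. In the neighbour with 27 mM of X, the 43.8 h leaves 12.5% of X at 4.00 d, and that flask holds 8.21%.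

The earlier runs and the new flask are simulated for an exercise, noise included.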